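**Plan**

- Cuts: the formyl group goes back to a C8 methyl ester and ring B to a cyclohexane-1,3-dione. The dione is cut at C1'–C6' and C3'–C4' (methyl ketone plus acrylate) and at C3'–prenyl. The pyran ring is cut at C3–C4 and O1–C2 (ortho-quinone methide plus aldehyde), and C4–C4a goes back to formaldehyde on a phloroglucinol ester.
- Feature: in ring B, C3' lies between the oxygen-bearing C2' and C4'. This is C2 of a cyclohexane-1,3-dione, its only doubly activated carbon, so ring B can be built saturated from the C1' methylene ketone and prenylated at one site before dehydrogenation.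
- Forward order: ring A (bought) → pyran ring (steps 2–4) → methyl ketone side chain (steps 5–6) → ring B by Michael–Claisen annulation (step 7) → C3' prenylation (step 8) → aromatisation (step 9) → ester to aldehyde and deprotection (steps 10–13).
- Stereochemistry: C3 is the only stereocentre. It is set in step 3 by enamine catalysis with an (R)-diarylprolinol silyl ether, carries no acidifying group afterwards, and ends as (3R).

Key step: step 7

Remark: isoflavan numbering is used (O1, C2–C4, C4a–C8a; ring B C1'–C6'); the C3 descriptor changes from S (allyl stage) to R (from ketone 10 on) through CIP priorities only, with no inversion.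

**Route**

Step 1
Reactants: 1 methyl 2,4,6-trihydroxybenzoate
Product: 2 methyl 2,6-dihydroxy-4-methoxybenzoate
Conditions: MeOH (1.1 equiv), PPh3, DIAD, THF, 0 °C to rt
Reagents that add atoms: methanol, CO
Why: Mitsunobu etherification should pick the 4-hydroxyl, which is the most acidic and the one not hydrogen-bonded to the ester, and no stereocentre is formed.

Step 2
Reactants: 2 methyl 2,6-dihydroxy-4-methoxybenzoate
Product: 3 methyl 2,6-dihydroxy-4-methoxy-3-[(4-methylphenyl)sulfonylmethyl]benzoate
Conditions: p-TolSO2Na (1.5 equiv), (CH2O)n (0.9 equiv), HCO2H–H2O, rt to 40 °C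
Reagents that add atoms: formaldehyde (as paraformaldehyde), C=O; sodium 4-methylbenzenesulfinate, [Na+].[O-]S(=O)c1ccc(C)cc1
Why: In this Mannich-type three-component sulfonylmethylation the phenol is hydroxymethylated at one of its two equivalent free positions and the benzylic cation is trapped at sulfur by the sulfinate, while a deficit of formaldehyde should hold back a second substitution.

Step 3
Reactants: 3 methyl 2,6-dihydroxy-4-methoxy-3-[(4-methylphenyl)sulfonylmethyl]benzoate; 4 pent-4-enal
Product: 7 methyl (3S)-2,7-dihydroxy-5-methoxy-3-(prop-2-enyl)chromane-8-carboxylate (lactol; both C2 epimers), via ortho-quinone methide 5 (not isolated), via ring-opened hydroxy aldehyde 6 (not isolated)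
Conditions: (R)-2-[diphenyl(trimethylsilyloxy)methyl]pyrrolidine (20 mol %), 4 (2 equiv), Na2CO3, CH2Cl2, 0 °C to rt; aqueous work-up
Reagents that add atoms: pent-4-enal (4), C=CCCC=O
Why: Base-induced 1,4-elimination of sulfinate gives quinone methide 5 (its para tautomer leads to the same adduct), the E-enamine of 4 adds through its α-carbon to the methide CH2 (enamine Michael addition, formal [4+2] annulation) and the phenol closes on the released aldehyde 6 to the lactol; the C(Ph)2OSiMe3 group of the (R)-catalyst shields one enamine face, so the new centre should form as (S).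

Step 4
Reactants: 7 methyl (3S)-2,7-dihydroxy-5-methoxy-3-(prop-2-enyl)chromane-8-carboxylate
Product: 8 methyl (3S)-7-hydroxy-5-methoxy-3-(prop-2-enyl)chromane-8-carboxylate
Conditions: Et3SiH (3 equiv), BF3·OEt2 (2 equiv), CH2Cl2, -78 to -20 °C
Reagents that add atoms: none
Why: In this ionic hydrogenation the Lewis acid ionises the anomeric hydroxyl to the 2-chromanyl oxocarbenium ion, which the silane reduces at low temperature before C3–H can be lost, and the terminal alkene, phenol and ester are inert.

Step 5
Reactants: 8 methyl (3S)-7-hydroxy-5-methoxy-3-(prop-2-enyl)chromane-8-carboxylate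
Product: 9 methyl (3S)-5-methoxy-7-(methoxymethoxy)-3-(prop-2-enyl)chromane-8-carboxylate
Conditions: NaH, MOMCl, DMF, 0 °C
Reagents that add atoms: chloromethyl methyl ether, COCCl
Why: Williamson-type O-alkylation of the sodium phenoxide (the chelated OH needs the strong base) installs a base-stable acetal that carries O7 through the enolate chemistry.

Step 6
Reactants: 9 methyl (3S)-5-methoxy-7-(methoxymethoxy)-3-(prop-2-enyl)chromane-8-carboxylate
Product: 10 methyl (3R)-5-methoxy-7-(methoxymethoxy)-3-(2-oxopropyl)chromane-8-carboxylate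
Conditions: PdCl2 (10 mol %), Cu(OAc)2 (20 mol %), O2 (1 atm), DMA–H2O (7:1), rt
Reagents that add atoms: water, O
Why: In this Tsuji–Wacker oxidation divalent palladium activates the terminal alkene, water attacks the internal carbon (Markovnikov) and the copper salt with O2 turns the catalyst over, giving the methyl ketone without touching C3.

Step 7
Reactants: 10 methyl (3R)-5-methoxy-7-(methoxymethoxy)-3-(2-oxopropyl)chromane-8-carboxylate; 11 methyl acrylate
Product: 13 methyl (3R)-3-(2,4-dioxocyclohexyl)-5-methoxy-7-(methoxymethoxy)chromane-8-carboxylate (mixture at C1'), via Michael adduct keto ester 12 (not isolated)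
Conditions: t-BuOK (2.2 equiv), 11 (1.05 equiv, slow addition), THF, -10 °C to rt; then aq. HCl
Reagents that add atoms: methyl acrylate (11), C=CC(=O)OC
Why: t-BuOK equilibrates the ketone enolates, and the more substituted one, at the methylene on C3 (future C1'), adds to methyl acrylate to form C1'–C6' (Michael addition) and give keto ester 12. Proton transfer then gives the methyl-side enolate of 12, whose carbon (C3') acylates on the ester carbonyl (C4') in a 6-exo-trig Claisen closure with loss of methoxide, so ring B arises as the cyclohexane-1,3-dione. The closest known reaction type is the base-mediated consecutive Michael–Claisen annulation of alkyl methyl ketones with acrylates to 4-substituted cyclohexane-1,3-diones. The only new centre, C1', forms without control and is erased on aromatisation, while C3 has no acidifying group and no leaving group β to the enolate and should keep its configuration. The step needs methylene-over-methyl regioselectivity: the conjugate addition is reversible, the adduct through the methyl group could cyclise only through a hindered branched enolate, and the adduct through the methylene closes fast through a primary enolate to the dione, whose deprotonation by the second equivalent of base makes that channel irreversible. Slow addition of one equivalent of acrylate in the cold should hold back a second conjugate addition.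

Step 8
Reactants: 13 methyl (3R)-3-(2,4-dioxocyclohexyl)-5-methoxy-7-(methoxymethoxy)chromane-8-carboxylate; 14 1-bromo-3-methylbut-2-ene
Product: 15 methyl (3R)-5-methoxy-7-(methoxymethoxy)-3-[3-(3-methylbut-2-enyl)-2,4-dioxocyclohexyl]chromane-8-carboxylate (diastereomers and enol forms)
Conditions: 14 (1.2 equiv), KOH (1.0 equiv), H2O–1,4-dioxane, 0 °C to rt
Reagents that add atoms: 1-bromo-3-methylbut-2-ene (14), CC(C)=CCBr
Why: The dione enolate is C-alkylated at the carbon between the two carbonyls (C3'), the only doubly activated position, and the aqueous medium hydrogen-bonds the enolate oxygens so that C- is favoured over O-alkylation; the sp3 centres of ring B are transient.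

Step 9
Reactants: 15 methyl (3R)-5-methoxy-7-(methoxymethoxy)-3-[3-(3-methylbut-2-enyl)-2,4-dioxocyclohexyl]chromane-8-carboxylate
Product: 17 methyl (3R)-3-[2,4-bis(tert-butyldimethylsilyloxy)-3-(3-methylbut-2-enyl)phenyl]-5-methoxy-7-(methoxymethoxy)chromane-8-carboxylate, via bis-silyl dienol ether 16 (not isolated)
Conditions: TBSOTf (2.5 equiv), Et3N, CH2Cl2, 0 °C to rt; pentane trituration and filtration; then DDQ (1.05 equiv), 2,6-lutidine, CH2Cl2, 0 °C
Reagents that add atoms: tert-butyldimethylsilyl trifluoromethanesulfonate, CC(C)(C)[Si](C)(C)OS(=O)(=O)C(F)(F)F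
Why: Soft enolisation with silyl triflate and amine gives the 1,3-bis(silyloxy)cyclohexadiene 16 (its double-bond isomer converges on the same arene), and DDQ abstracts an allylic hydride to an oxygen-stabilised cation that loses a proton to the arene (silyl enol ether dehydrogenation), giving the 2',4'-dioxygenated ring B with the prenyl group fixed at C3'.

Step 10
Reactants: 17 methyl (3R)-3-[2,4-bis(tert-butyldimethylsilyloxy)-3-(3-methylbut-2-enyl)phenyl]-5-methoxy-7-(methoxymethoxy)chromane-8-carboxylate
Product: 18 [(3R)-3-[2,4-bis(tert-butyldimethylsilyloxy)-3-(3-methylbut-2-enyl)phenyl]-5-methoxy-7-(methoxymethoxy)chroman-8-yl]methanol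
Conditions: i-Bu2AlH (3 equiv), CH2Cl2, -78 to 0 °C
Reagents that add atoms: none
Why: Two hydride transfers from the aluminium hydride reduce the hindered aryl ester to the benzylic alcohol, while aryl silyl ethers, the MOM acetal and the prenyl alkene do not react.

Step 11
Reactants: 18 [(3R)-3-[2,4-bis(tert-butyldimethylsilyloxy)-3-(3-methylbut-2-enyl)phenyl]-5-methoxy-7-(methoxymethoxy)chroman-8-yl]methanol
Product: 19 (3R)-3-[2,4-bis(tert-butyldimethylsilyloxy)-3-(3-methylbut-2-enyl)phenyl]-5-methoxy-7-(methoxymethoxy)chromane-8-carbaldehyde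
Conditions: MnO2 (activated, excess), CH2Cl2, rt
Reagents that add atoms: none
Why: Heterogeneous MnO2 oxidation is selective for the electron-rich benzylic alcohol and stops at the aldehyde.

Step 12
Reactants: 19 (3R)-3-[2,4-bis(tert-butyldimethylsilyloxy)-3-(3-methylbut-2-enyl)phenyl]-5-methoxy-7-(methoxymethoxy)chromane-8-carbaldehyde
Product: 20 (3R)-3-[2,4-dihydroxy-3-(3-methylbut-2-enyl)phenyl]-5-methoxy-7-(methoxymethoxy)chromane-8-carbaldehyde
Conditions: Bu4NF (2.2 equiv), AcOH (2.2 equiv), THF, 0 °C
Reagents that add atoms: none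
Why: Fluoride-driven Si–O cleavage frees both ring B phenols, and the acetic acid buffer keeps the aldehyde from seeing free phenoxide or basic fluoride.

Step 13
Reactants: 20 (3R)-3-[2,4-dihydroxy-3-(3-methylbut-2-enyl)phenyl]-5-methoxy-7-(methoxymethoxy)chromane-8-carbaldehyde
Product: 21 (3R)-3-[2,4-dihydroxy-3-(3-methylbut-2-enyl)phenyl]-7-hydroxy-5-methoxychromane-8-carbaldehyde
Conditions: HCl (1 M), MeOH–THF, rt; aqueous work-up
Reagents that add atoms: none
Why: Acid-catalysed acetal methanolysis removes the MOM group, which is especially labile next to the chelating formyl group, under conditions mild enough that the ortho-prenyl phenol should not cyclise; C3 is untouched and the (3R) target results.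

**Compound list**

1 | methyl 2,4,6-trihydroxybenzoate | COC(=O)c1c(O)cc(O)cc1O | starting material
2 | methyl 2,6-dihydroxy-4-methoxybenzoate | COC(=O)c1c(O)cc(OC)cc1O | intermediate
3 | methyl 2,6-dihydroxy-4-methoxy-3-[(4-methylphenyl)sulfonylmethyl]benzoate | COC(=O)c1c(O)cc(OC)c(CS(=O)(=O)c2ccc(C)cc2)c1O | intermediate
4 | pent-4-enal | C=CCCC=O | starting material
5 | methyl 2-hydroxy-4-methoxy-5-methylidene-6-oxocyclohexa-1,3-diene-1-carboxylate (ortho-quinone methide) | COC(=O)C1=C(O)C=C(OC)C(=C)C1=O | intermediate (not isolated)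
6 | methyl 3-[(2S)-2-formylpent-4-enyl]-2,6-dihydroxy-4-methoxybenzoate | COC(=O)c1c(O)cc(OC)c(C[C@H](CC=C)C=O)c1O | intermediate (not isolated)
7 | methyl (3S)-2,7-dihydroxy-5-methoxy-3-(prop-2-enyl)chromane-8-carboxylate (both C2 epimers) | COc1cc(O)c(C(=O)OC)c2c1C[C@H](CC=C)C(O)O2 | intermediate
8 | methyl (3S)-7-hydroxy-5-methoxy-3-(prop-2-enyl)chromane-8-carboxylate | COc1cc(O)c(C(=O)OC)c2c1C[C@H](CC=C)CO2 | intermediate
9 | methyl (3S)-5-methoxy-7-(methoxymethoxy)-3-(prop-2-enyl)chromane-8-carboxylate | COc1cc(OCOC)c(C(=O)OC)c2c1C[C@H](CC=C)CO2 | intermediate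
10 | methyl (3R)-5-methoxy-7-(methoxymethoxy)-3-(2-oxopropyl)chromane-8-carboxylate | COc1cc(OCOC)c(C(=O)OC)c2c1C[C@H](CC(C)=O)CO2 | intermediate
11 | methyl acrylate | C=CC(=O)OC | starting material
12 | methyl (3R)-5-methoxy-3-(6-methoxy-2,6-dioxohexan-3-yl)-7-(methoxymethoxy)chromane-8-carboxylate (mixture at C1') | COc1cc(OCOC)c(C(=O)OC)c2c1C[C@H](C(CCC(=O)OC)C(C)=O)CO2 | intermediate (not isolated)
13 | methyl (3R)-3-(2,4-dioxocyclohexyl)-5-methoxy-7-(methoxymethoxy)chromane-8-carboxylate (mixture at C1') | COc1cc(OCOC)c(C(=O)OC)c2c1C[C@H](C1CCC(=O)CC1=O)CO2 | intermediate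
14 | 1-bromo-3-methylbut-2-ene | CC(C)=CCBr | starting material
15 | methyl (3R)-5-methoxy-7-(methoxymethoxy)-3-[3-(3-methylbut-2-enyl)-2,4-dioxocyclohexyl]chromane-8-carboxylate | COc1cc(OCOC)c(C(=O)OC)c2c1C[C@H](C1CCC(=O)C(CC=C(C)C)C1=O)CO2 | intermediate
16 | methyl (3R)-3-[2,4-bis(tert-butyldimethylsilyloxy)-3-(3-methylbut-2-enyl)cyclohexa-2,4-dienyl]-5-methoxy-7-(methoxymethoxy)chromane-8-carboxylate | COc1cc(OCOC)c(C(=O)OC)c2c1C[C@H](C1CC=C(O[Si](C)(C)C(C)(C)C)C(CC=C(C)C)=C1O[Si](C)(C)C(C)(C)C)CO2 | intermediate (not isolated)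
17 | methyl (3R)-3-[2,4-bis(tert-butyldimethylsilyloxy)-3-(3-methylbut-2-enyl)phenyl]-5-methoxy-7-(methoxymethoxy)chromane-8-carboxylate | COc1cc(OCOC)c(C(=O)OC)c2c1C[C@H](c1ccc(O[Si](C)(C)C(C)(C)C)c(CC=C(C)C)c1O[Si](C)(C)C(C)(C)C)CO2 | intermediate
18 | [(3R)-3-[2,4-bis(tert-butyldimethylsilyloxy)-3-(3-methylbut-2-enyl)phenyl]-5-methoxy-7-(methoxymethoxy)chroman-8-yl]methanol | COc1cc(OCOC)c(CO)c2c1C[C@H](c1ccc(O[Si](C)(C)C(C)(C)C)c(CC=C(C)C)c1O[Si](C)(C)C(C)(C)C)CO2 | intermediate
19 | (3R)-3-[2,4-bis(tert-butyldimethylsilyloxy)-3-(3-methylbut-2-enyl)phenyl]-5-methoxy-7-(methoxymethoxy)chromane-8-carbaldehyde | COc1cc(OCOC)c(C=O)c2c1C[C@H](c1ccc(O[Si](C)(C)C(C)(C)C)c(CC=C(C)C)c1O[Si](C)(C)C(C)(C)C)CO2 | intermediate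
20 | (3R)-3-[2,4-dihydroxy-3-(3-methylbut-2-enyl)phenyl]-5-methoxy-7-(methoxymethoxy)chromane-8-carbaldehyde | COc1cc(OCOC)c(C=O)c2c1C[C@H](c1ccc(O)c(CC=C(C)C)c1O)CO2 | intermediate
21 | (3R)-3-[2,4-dihydroxy-3-(3-methylbut-2-enyl)phenyl]-7-hydroxy-5-methoxychromane-8-carbaldehyde | COc1cc(O)c(C=O)c2c1C[C@H](c1ccc(O)c(CC=C(C)C)c1O)CO2 | target

**Step count and risks**

Total steps: 13. Longest linear sequence: 13 steps (1 to 21); compounds 4, 11 and 14 are bought and enter directly.

Risk 1, step 7. The conjugate addition may run through the methyl-side enolate (giving the 2-substituted dione) or go on to a double adduct. The fallback fixes the C1'–C6' bond on an aldehyde, which has only one α-carbon. It sets out from 9: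
- Lemieux–Johnson cleavage (OsO4 cat., NaIO4, 2,6-lutidine, dioxane–H2O) should give the aldehyde methyl (3R)-5-methoxy-7-(methoxymethoxy)-3-(2-oxoethyl)chromane-8-carboxylate F1.
- Its pyrrolidine enamine is alkylated with methyl acrylate (Stork enamine reaction; MeCN, reflux, then aqueous AcOH) to the formyl ester methyl (3R)-5-methoxy-3-(5-methoxy-1,5-dioxopentan-2-yl)-7-(methoxymethoxy)chromane-8-carboxylate F2.
- MeMgBr in THF at -78 °C, quenched cold to avoid lactonisation, adds to the aldehyde alone and gives the hydroxy ester methyl (3R)-3-(2-hydroxy-6-methoxy-6-oxohexan-3-yl)-5-methoxy-7-(methoxymethoxy)chromane-8-carboxylate F3.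
- Dess–Martin oxidation gives keto ester 12 as an isolated compound, and t-BuOK in THF closes it by the same Claisen acylation to dione 13, where the route is rejoined.

Risk 2, step 3. Facial discrimination at an unsubstituted methide may be poor, or the amine catalyst may be N-alkylated by the quinone methide so that a racemic background reaction takes over. The fallback sets C3 by an Evans alkylation and sets out from 2:
- Vilsmeier–Haack formylation (POCl3, DMF) gives methyl 3-formyl-2,6-dihydroxy-4-methoxybenzoate F4.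
- NaH and MOMCl give methyl 3-formyl-4-methoxy-2,6-bis(methoxymethoxy)benzoate F5.
- NaBH4 gives methyl 3-(hydroxymethyl)-4-methoxy-2,6-bis(methoxymethoxy)benzoate F6.
- CBr4 and PPh3 give the bromide methyl 3-(bromomethyl)-4-methoxy-2,6-bis(methoxymethoxy)benzoate F7.
- The imide (4R)-4-benzyl-3-(pent-4-enoyl)oxazolidin-2-one F8 is made from the commercial (R)-auxiliary, n-BuLi and pent-4-enoyl chloride.
- F8 is deprotonated with NaN(SiMe3)2 at -78 °C and alkylated by F7 on the face opposite the benzyl group, giving methyl 3-[(2S)-2-[(4R)-4-benzyl-2-oxooxazolidine-3-carbonyl]pent-4-enyl]-4-methoxy-2,6-bis(methoxymethoxy)benzoate F9.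
- LiBH4 in the cold removes the auxiliary reductively to methyl 3-[(2S)-2-(hydroxymethyl)pent-4-enyl]-4-methoxy-2,6-bis(methoxymethoxy)benzoate F10.
- HCl in MeOH frees both phenols to give methyl 2,6-dihydroxy-3-[(2S)-2-(hydroxymethyl)pent-4-enyl]-4-methoxybenzoate F11.
- Mitsunobu etherification (PPh3, DIAD, THF) closes the pyran ring through the only phenol that can reach the primary alcohol, and the route is rejoined at 8.

Risk 3, step 9. DDQ may over-oxidise by abstracting hydride from the benzylic C3–H or C4–H2 of the chromane (loss of the stereocentre, isoflavene formation) or attack the prenyl group, and the silyl triflate may strip the MOM acetal. The fallback dehydrogenates through an enolate and sets out from 15: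
- TBSCl and Et3N give the vinylogous silyl ester methyl (3R)-3-[4-(tert-butyldimethylsilyloxy)-3-(3-methylbut-2-enyl)-2-oxocyclohex-3-enyl]-5-methoxy-7-(methoxymethoxy)chromane-8-carboxylate F12; the isomer silylated at O2' would behave alike.
- LiN(i-Pr)2 in THF at -78 °C, then N-tert-butylbenzenesulfinimidoyl chloride, dehydrogenates the α'-position, and the cross-conjugated dienone tautomerises to the phenol methyl (3R)-3-[4-(tert-butyldimethylsilyloxy)-2-hydroxy-3-(3-methylbut-2-enyl)phenyl]-5-methoxy-7-(methoxymethoxy)chromane-8-carboxylate F13.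
- TBSCl and imidazole in DMF silylate the remaining phenol, and the route is rejoined at 17.

**Further compounds**

F1 | step 7 | methyl (3R)-5-methoxy-7-(methoxymethoxy)-3-(2-oxoethyl)chromane-8-carboxylate | COc1cc(OCOC)c(C(=O)OC)c2c1C[C@H](CC=O)CO2
F2 | step 7 | methyl (3R)-5-methoxy-3-(5-methoxy-1,5-dioxopentan-2-yl)-7-(methoxymethoxy)chromane-8-carboxylate | COc1cc(OCOC)c(C(=O)OC)c2c1C[C@H](C(C=O)CCC(=O)OC)CO2
F3 | step 7 | methyl (3R)-3-(2-hydroxy-6-methoxy-6-oxohexan-3-yl)-5-methoxy-7-(methoxymethoxy)chromane-8-carboxylate | COc1cc(OCOC)c(C(=O)OC)c2c1C[C@H](C(C(C)O)CCC(=O)OC)CO2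
F4 | step 3 | methyl 3-formyl-2,6-dihydroxy-4-methoxybenzoate | COC(=O)c1c(O)cc(OC)c(C=O)c1O
F5 | step 3 | methyl 3-formyl-4-methoxy-2,6-bis(methoxymethoxy)benzoate | COC(=O)c1c(OCOC)cc(OC)c(C=O)c1OCOC
F6 | step 3 | methyl 3-(hydroxymethyl)-4-methoxy-2,6-bis(methoxymethoxy)benzoate | COC(=O)c1c(OCOC)cc(OC)c(CO)c1OCOC
F7 | step 3 | methyl 3-(bromomethyl)-4-methoxy-2,6-bis(methoxymethoxy)benzoate | COC(=O)c1c(OCOC)cc(OC)c(CBr)c1OCOC
F8 | step 3 | (4R)-4-benzyl-3-(pent-4-enoyl)oxazolidin-2-one | C=CCCC(=O)N1[C@H](Cc2ccccc2)COC1=O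
F9 | step 3 | methyl 3-[(2S)-2-[(4R)-4-benzyl-2-oxooxazolidine-3-carbonyl]pent-4-enyl]-4-methoxy-2,6-bis(methoxymethoxy)benzoate | COC(=O)c1c(OCOC)cc(OC)c(C[C@H](CC=C)C(=O)N2[C@H](Cc3ccccc3)COC2=O)c1OCOC
F10 | step 3 | methyl 3-[(2S)-2-(hydroxymethyl)pent-4-enyl]-4-methoxy-2,6-bis(methoxymethoxy)benzoate | COC(=O)c1c(OCOC)cc(OC)c(C[C@H](CC=C)CO)c1OCOC
F11 | step 3 | methyl 2,6-dihydroxy-3-[(2S)-2-(hydroxymethyl)pent-4-enyl]-4-methoxybenzoate | COC(=O)c1c(O)cc(OC)c(C[C@H](CC=C)CO)c1O
F12 | step 9 | methyl (3R)-3-[4-(tert-butyldimethylsilyloxy)-3-(3-methylbut-2-enyl)-2-oxocyclohex-3-enyl]-5-methoxy-7-(methoxymethoxy)chromane-8-carboxylate | COc1cc(OCOC)c(C(=O)OC)c2c1C[C@H](C1CCC(O[Si](C)(C)C(C)(C)C)=C(CC=C(C)C)C1=O)CO2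
F13 | step 9 | methyl (3R)-3-[4-(tert-butyldimethylsilyloxy)-2-hydroxy-3-(3-methylbut-2-enyl)phenyl]-5-methoxy-7-(methoxymethoxy)chromane-8-carboxylate | COc1cc(OCOC)c(C(=O)OC)c2c1C[C@H](c1ccc(O[Si](C)(C)C(C)(C)C)c(CC=C(C)C)c1O)CO2
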